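**Retrosynthetic overview**
1. Target ⇒ its C1‑TIPS derivative ⇒ two bromonium‑induced etherifications in one flask on a ring‑A diol that carries a 7Z‑alkene, a 9‑OH/10‑Br bromohydrin and a 12E‑alkene. O9→C13 (6‑endo, Br at C12) closes ring C; O4→C7 (5‑exo, Br at C8) closes ring B.
2. 7Z‑alkene ⇒ alkyne. The C8–C9 bond ⇒ ring‑A alkynyllithium + (R)‑2‑bromohept‑4‑enal; anti addition sets C9 and the C10 bromine is carried in.
3. Ring A ⇒ 5‑endo opening at propargylic C3 of a (3R,4R)‑epoxide by the C6 hydroxyl. The epoxide ⇒ E‑enyne by Shi epoxidation.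
4. E‑enyne ⇒ hydrozirconation/alkynylation of a homopropargylic alcohol made by catalytic asymmetric propargylation. Bromoaldehyde ⇒ Johnson–Claisen, iBu2AlH, organocatalytic α‑bromination.
5. Ring order: A, then C, then B.

Assumption: locants C1–C15 run from the alkyne CH to the ethyl CH3; ring A = C3–O–C6 oxolane, ring B = C4–O–C7 oxolane, ring C = C9–O–C13 oxane; the biogenesis is taken to be hydroxy‑epoxide opening plus bromonium‑induced etherification of a linear C15 enyne.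

**Step 1**
Reactants: 1 3‑(trimethylsilyl)prop‑2‑ynal; 2 allenylboronic acid pinacol ester
Product: 4 (3R)‑1‑(trimethylsilyl)hexa‑1,5‑diyn‑3‑ol, via pinacolboryl ether 3 (not isolated)
Conditions: (R)‑TRIP [(R)‑3,3′‑bis(2,4,6‑triisopropylphenyl)‑BINOL hydrogen phosphate] (10 mol %), 4 Å MS, toluene, −20 °C; aqueous work‑up
Reagents that add atoms: none
Why: Chiral‑phosphoric‑acid‑catalysed asymmetric propargylation (SE2′ allenylboration through a closed six‑membered transition state), in which the (R)‑acid exposes the Re face of the aldehyde and sets C6 as R.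

**Step 2**
Reactants: 4 (3R)‑1‑(trimethylsilyl)hexa‑1,5‑diyn‑3‑ol; 5 (bromoethynyl)triisopropylsilane
Product: 7 (3R,5E)‑8‑(triisopropylsilyl)‑1‑(trimethylsilyl)oct‑5‑ene‑1,7‑diyn‑3‑ol, via bis‑zirconocene adduct 6 (not isolated)
Conditions: Cp2Zr(H)Cl (2.2 equiv), CH2Cl2, 0 °C to rt; then 5, Pd(PPh3)4 (5 mol %), ZnCl2 (20 mol %), THF, rt
Reagents that add atoms: none
Why: Hydrozirconation followed by Negishi‑type cross‑coupling, in which (after O–H metalation) Zr–H adds syn and terminally to the only uncapped alkyne and zerovalent palladium couples the E‑alkenyl metal to the bromoalkyne with retention, giving the 3E‑enyne.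

**Step 3**
Reactants: 7 (3R,5E)‑8‑(triisopropylsilyl)‑1‑(trimethylsilyl)oct‑5‑ene‑1,7‑diyn‑3‑ol
Product: 8 (2R)‑1‑[(2R,3R)‑3‑(triisopropylsilylethynyl)oxiran‑2‑yl]‑4‑(trimethylsilyl)but‑3‑yn‑2‑ol
Conditions: D‑fructose‑derived Shi ketone (30 mol %), KHSO5 (as 2KHSO5·KHSO4·K2SO4), K2CO3, Bu4NHSO4 (cat.), MeCN–(MeO)2CH2–aq. Na2B4O7 buffer, 0 °C
Reagents that add atoms: potassium peroxymonosulfate KHSO5, [K+].[O-]S(=O)(=O)OO
Why: Shi asymmetric epoxidation of the only alkene present (conjugated E‑enynes are good substrates), whose spiro transition state gives the (R,R)‑trans‑epoxide (3R,4R) under reagent control, so the minor enantiomer of 7 ends up as a separable diastereomer.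

**Step 4**
Reactants: 8 (2R)‑1‑[(2R,3R)‑3‑(triisopropylsilylethynyl)oxiran‑2‑yl]‑4‑(trimethylsilyl)but‑3‑yn‑2‑ol
Product: 9 (2S,3R,5R)‑2‑(triisopropylsilylethynyl)‑5‑(trimethylsilylethynyl)oxolan‑3‑ol (ring A)
Conditions: (+)‑camphorsulfonic acid (15 mol %), CH2Cl2, 0 °C to rt
Reagents that add atoms: none
Why: Acid‑catalysed 5‑endo‑tet opening of a 3,4‑epoxy alcohol (hydroxy‑epoxide cyclisation), favoured because the 4‑exo path would give an oxetane and propargylic C3 is the SN2‑activated end, so backside attack by O6 inverts C3 (R to S), leaves C4 and C6 untouched and places the new C4‑OH cis to the C6 side chain.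

**Step 5**
Reactants: 10 pent‑1‑en‑3‑ol (racemic); 11 triethyl orthoacetate
Product: 13 ethyl (4E)‑hept‑4‑enoate, via mixed ketene acetal 12 (not isolated)
Conditions: EtCO2H (cat.), 140 °C, EtOH distilled off
Reagents that add atoms: none
Why: Johnson–Claisen rearrangement, whose chair transition state with the ethyl group equatorial gives the 12E‑alkene (at least 95:5).

**Step 6**
Reactants: 13 ethyl (4E)‑hept‑4‑enoate
Product: 15 (4E)‑hept‑4‑enal, via aluminium hemiacetal 14 (not isolated)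
Conditions: iBu2AlH (1.05 equiv), CH2Cl2, −78 °C; aqueous work‑up
Reagents that add atoms: none
Why: Partial ester reduction, in which the tetrahedral aluminium hemiacetal survives at −78 °C and collapses to the aldehyde only on work‑up, leaving the alkene untouched.

**Step 7**
Reactants: 15 (4E)‑hept‑4‑enal
Product: 16 (2R,4E)‑2‑bromohept‑4‑enal
Conditions: (R)‑2‑{bis[3,5‑bis(trifluoromethyl)phenyl](trimethylsilyloxy)methyl}pyrrolidine (10 mol %), 4,4‑dibromo‑2,6‑di‑tert‑butylcyclohexa‑2,5‑dienone (1.0 equiv), PhCO2H (cat.), CH2Cl2–pentane, −40 °C; cold silica plug, used at once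
Reagents that add atoms: 4,4‑dibromo‑2,6‑di‑tert‑butylcyclohexa‑2,5‑dien‑1‑one, CC(C)(C)C1=CC(Br)(Br)C=C(C(C)(C)C)C1=O
Why: Enamine‑catalysed asymmetric α‑bromination, in which the mild Br donor reacts with the E‑enamine far faster than with the alkene and enters on the face remote from the diaryl(silyloxy)methyl group, so the (R)‑catalyst sets C10 as R.

**Step 8**
Reactants: 9 (2S,3R,5R)‑2‑(triisopropylsilylethynyl)‑5‑(trimethylsilylethynyl)oxolan‑3‑ol; 16 (2R,4E)‑2‑bromohept‑4‑enal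
Product: 19 (2S,3R,5R)‑5‑[(3S,4R,6E)‑4‑bromo‑3‑hydroxynon‑6‑en‑1‑yn‑1‑yl]‑2‑(triisopropylsilylethynyl)oxolan‑3‑ol, via dilithio acetylide alkoxide 17 (not isolated), via dilithium dialkoxide 18 (not isolated)
Conditions: MeLi·LiBr (2.05 equiv), THF, −78 °C to rt; −78 °C, 16; AcOH (2.2 equiv), −78 °C
Reagents that add atoms: none
Why: Desilylative lithiation (MeLi removes only the small SiMe3 group) followed by 1,2‑addition to an α‑haloaldehyde under Cornforth–Evans control gives the anti bromohydrin (9S,10R), and the cold acid quench stops the alkoxide from closing to the epoxide.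

**Step 9**
Reactants: 19 (2S,3R,5R)‑5‑[(3S,4R,6E)‑4‑bromo‑3‑hydroxynon‑6‑en‑1‑yn‑1‑yl]‑2‑(triisopropylsilylethynyl)oxolan‑3‑ol
Product: 20 (2S,3R,5R)‑5‑[(1Z,3S,4R,6E)‑4‑bromo‑3‑hydroxynona‑1,6‑dien‑1‑yl]‑2‑(triisopropylsilylethynyl)oxolan‑3‑ol
Conditions: H2 (1 atm), Pd/CaCO3 poisoned with Pb(OAc)2, quinoline, EtOAc, rt, stopped after 1 equiv H2
Reagents that add atoms: none
Why: Lindlar‑type syn semi‑hydrogenation of the unhindered 1,4‑dioxygenated alkyne gives the 7Z‑alkene, while the TIPS‑shielded alkyne, the E‑alkene and the C–Br bond are left intact.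

**Step 10**
Reactants: 20 (2S,3R,5R)‑5‑[(1Z,3S,4R,6E)‑4‑bromo‑3‑hydroxynona‑1,6‑dien‑1‑yl]‑2‑(triisopropylsilylethynyl)oxolan‑3‑ol
Product: 22 (3S,4R,6R,7S,8R,9R,10R,12S,13R)‑8,10,12‑tribromo‑3,6:4,7:9,13‑triepoxy‑1‑(triisopropylsilyl)pentadec‑1‑yne, via ring C bromo‑ether 21 (not isolated)
Conditions: NBS (2.2 equiv), 4 Å MS, MeCN, −20 to 0 °C, dark
Reagents that add atoms: N‑bromosuccinimide, O=C1CCC(=O)N1Br
Why: Proposed new method: two bromoetherifications in one flask (closest known type: NBS or tetrabromocyclohexadienone cyclisation of hydroxy‑alkenes to Laurencia bromo‑ethers), in which the electron‑richer 12E‑alkene reacts first and O9 closes ring C 6‑endo at C13 through an all‑equatorial chair because the C10 bromine disfavours positive charge at C12 (anti addition to the E‑alkene gives 12S,13R), and the deactivated 7Z‑alkene then takes the only hydroxyl within reach, O4 held cis on ring A, 5‑exo at C7 from the rotamer in which the C6–O bond rather than the C5 methylene eclipses the Z‑alkene, so C8 ends endo over the ring oxygen (7S) and anti addition to the Z‑alkene gives 8R.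

**Step 11**
Reactants: 22 (3S,4R,6R,7S,8R,9R,10R,12S,13R)‑8,10,12‑tribromo‑3,6:4,7:9,13‑triepoxy‑1‑(triisopropylsilyl)pentadec‑1‑yne
Product: 23 (3S,4R,6R,7S,8R,9R,10R,12S,13R)‑8,10,12‑tribromo‑3,6:4,7:9,13‑triepoxypentadec‑1‑yne (target)
Conditions: Bu4NF (1.2 equiv), AcOH (1.2 equiv), THF, 0 °C
Reagents that add atoms: none
Why: Fluoride‑induced protodesilylation of the alkynylsilane, buffered with acetic acid so that the secondary bromides do not eliminate and no stereocentre is touched.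

**Compound list**
1 | 3‑(trimethylsilyl)prop‑2‑ynal | C[Si](C)(C)C#CC=O | starting material
2 | allenylboronic acid pinacol ester | C=C=CB1OC(C)(C)C(C)(C)O1 | starting material
3 | pinacolboryl ether of 4 | C[Si](C)(C)C#C[C@H](OB1OC(C)(C)C(C)(C)O1)CC#C | intermediate
4 | (3R)‑1‑(trimethylsilyl)hexa‑1,5‑diyn‑3‑ol | C[Si](C)(C)C#C[C@H](O)CC#C | intermediate
5 | (bromoethynyl)triisopropylsilane | BrC#C[Si](C(C)C)(C(C)C)C(C)C | starting material
6 | O‑zirconated (E)‑alkenylzirconocene from 4 (Cp drawn σ‑bonded) | C[Si](C)(C)C#C[C@H](O[Zr](Cl)(C1C=CC=C1)C1C=CC=C1)C/C=C/[Zr](Cl)(C1C=CC=C1)C1C=CC=C1 | intermediate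
7 | (3R,5E)‑8‑(triisopropylsilyl)‑1‑(trimethylsilyl)oct‑5‑ene‑1,7‑diyn‑3‑ol | C[Si](C)(C)C#C[C@H](O)C/C=C/C#C[Si](C(C)C)(C(C)C)C(C)C | intermediate
8 | (2R)‑1‑[(2R,3R)‑3‑(triisopropylsilylethynyl)oxiran‑2‑yl]‑4‑(trimethylsilyl)but‑3‑yn‑2‑ol | C[Si](C)(C)C#C[C@H](O)C[C@H]1O[C@@H]1C#C[Si](C(C)C)(C(C)C)C(C)C | intermediate
9 | (2S,3R,5R)‑2‑(triisopropylsilylethynyl)‑5‑(trimethylsilylethynyl)oxolan‑3‑ol | CC(C)[Si](C#C[C@@H]1O[C@@H](C#C[Si](C)(C)C)C[C@H]1O)(C(C)C)C(C)C | intermediate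
10 | pent‑1‑en‑3‑ol (racemic) | C=CC(O)CC | starting material
11 | triethyl orthoacetate | CC(OCC)(OCC)OCC | starting material
12 | 1‑ethoxy‑1‑(pent‑1‑en‑3‑yloxy)ethene | C=C(OCC)OC(CC)C=C | intermediate
13 | ethyl (4E)‑hept‑4‑enoate | CC/C=C/CCC(=O)OCC | intermediate
14 | diisobutylaluminium hemiacetal of 13 | CC/C=C/CCC(OCC)O[Al](CC(C)C)CC(C)C | intermediate
15 | (4E)‑hept‑4‑enal | CC/C=C/CCC=O | intermediate
16 | (2R,4E)‑2‑bromohept‑4‑enal | CC/C=C/C[C@@H](Br)C=O | intermediate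
17 | dilithio acetylide alkoxide from 9 | CC(C)[Si](C#C[C@@H]1O[C@@H](C#C[Li])C[C@H]1O[Li])(C(C)C)C(C)C | intermediate
18 | dilithium dialkoxide of 19 | CC(C)[Si](C#C[C@@H]1O[C@@H](C#C[C@H](O[Li])[C@H](Br)C/C=C/CC)C[C@H]1O[Li])(C(C)C)C(C)C | intermediate
19 | (2S,3R,5R)‑5‑[(3S,4R,6E)‑4‑bromo‑3‑hydroxynon‑6‑en‑1‑yn‑1‑yl]‑2‑(triisopropylsilylethynyl)oxolan‑3‑ol | CC(C)[Si](C#C[C@@H]1O[C@@H](C#C[C@H](O)[C@H](Br)C/C=C/CC)C[C@H]1O)(C(C)C)C(C)C | intermediate
20 | (2S,3R,5R)‑5‑[(1Z,3S,4R,6E)‑4‑bromo‑3‑hydroxynona‑1,6‑dien‑1‑yl]‑2‑(triisopropylsilylethynyl)oxolan‑3‑ol | CC(C)[Si](C#C[C@@H]1O[C@@H](/C=C\[C@H](O)[C@H](Br)C/C=C/CC)C[C@H]1O)(C(C)C)C(C)C | intermediate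
21 | (2S,3R,5R)‑5‑{(Z)‑2‑[(2S,3R,5S,6R)‑3,5‑dibromo‑6‑ethyloxan‑2‑yl]ethenyl}‑2‑(triisopropylsilylethynyl)oxolan‑3‑ol | CC(C)[Si](C#C[C@@H]1O[C@@H](/C=C\[C@@H]2O[C@H](CC)[C@@H](Br)C[C@H]2Br)C[C@H]1O)(C(C)C)C(C)C | intermediate
22 | (3S,4R,6R,7S,8R,9R,10R,12S,13R)‑8,10,12‑tribromo‑3,6:4,7:9,13‑triepoxy‑1‑(triisopropylsilyl)pentadec‑1‑yne | CC(C)[Si](C#C[C@@H]1O[C@@H]2C[C@H]1O[C@@H]2[C@@H](Br)[C@@H]1O[C@H](CC)[C@@H](Br)C[C@H]1Br)(C(C)C)C(C)C | intermediate
23 | (3S,4R,6R,7S,8R,9R,10R,12S,13R)‑8,10,12‑tribromo‑3,6:4,7:9,13‑triepoxypentadec‑1‑yne | C#C[C@@H]1O[C@@H]2C[C@H]1O[C@@H]2[C@@H](Br)[C@@H]1O[C@H](CC)[C@@H](Br)C[C@H]1Br | target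

**Totals**
Total step count: 11. Longest linear sequence: 8 (steps 1–4 and 8–11).

**The three steps most likely to fail**

**Step 10, double bromoetherification.**
- O9 may close 5‑exo at C12 instead of 6‑endo at C13.
- O4 may attack the other face of the 7Z‑alkene and give the exo C7 epimer.
- The doubly allylic‑ether alkene may react slowly.

The fallback sets out from 20 and comes back at 22. It replaces the hydroxyl nucleophile of ring C by an epoxide oxygen with external bromide. K2CO3 in MeOH at 0 °C closes the bromohydrin to the (Z)‑vinyl trans‑9,10‑epoxide F1. One equivalent of NBS in MeCN, with no bromide present, closes ring B alone, because only O4–H can discharge a bromonium irreversibly; this gives the bicyclic 8‑bromo‑9,10‑epoxide F2, and the C7 epimers can be separated here. Br2 (1 equiv, CH2Cl2, −78 °C) then forms the 12,13‑bromonium. The epoxide oxygen can reach only the distal carbon C13. The resulting bicyclic oxonium ion is opened by bromide with inversion at C10, since C9 is shielded and deactivated by the C8 bromine. This gives 22 without any 5‑exo/6‑endo competition at the alkene.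

**Step 8, addition to the labile bromoaldehyde.**
- The alkoxide 18 may close to the epoxide.
- The diastereomer ratio may be modest.
- 16 may racemise.

The fallback sets out from 17 and 16 and comes back at 22. Adduct 18 is deliberately warmed to 0 °C so that it closes with inversion at C10 to the robust, chromatographable alkynyl trans‑9,10‑epoxide F3, where the minor diastereomer is removed. Semi‑hydrogenation over Pd/CaCO3 poisoned with Pb(OAc)2 gives the vinyl epoxide F1. The sequence through the bromo‑epoxide F2 described above then re‑installs the C10 bromine during ring‑C closure.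

**Step 7, organocatalytic α‑bromination.**
- The ee may erode.
- The alkene may be brominated.
- The product is hard to handle.

The fallback sets out from 13 and comes back at 16, and uses an auxiliary instead of a catalyst:
- LiOH hydrolysis gives (4E)‑hept‑4‑enoic acid F4.
- Pivaloyl chloride/Et3N, then lithiated (R)‑4‑benzyloxazolidin‑2‑one, gives the N‑acyl oxazolidinone F5.
- Bu2BOTf/iPr2NEt, then NBS at −78 °C, brominates the chelated Z‑boron enolate on the face away from the benzyl group and gives the (2R)‑bromo imide F6, which can be purified to a single diastereomer.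
- LiBH4 in wet Et2O releases (2R,4E)‑2‑bromohept‑4‑en‑1‑ol F7.
- Dess–Martin periodinane oxidises F7 under neutral conditions to 16.

**Further compounds**
F1 | step 10 | (2S,3R,5R)‑5‑{(Z)‑2‑[(2S,3S)‑3‑((E)‑pent‑2‑en‑1‑yl)oxiran‑2‑yl]ethenyl}‑2‑(triisopropylsilylethynyl)oxolan‑3‑ol | CC(C)[Si](C#C[C@@H]1O[C@@H](/C=C\[C@@H]2O[C@H]2C/C=C/CC)C[C@H]1O)(C(C)C)C(C)C
F2 | step 10 | (12E)‑8‑bromo‑3,6:4,7:9,10‑triepoxy‑1‑(triisopropylsilyl)pentadec‑12‑en‑1‑yne with C3 to C8 configured as in 22 and a trans (9R,10S)‑epoxide | CC(C)[Si](C#C[C@@H]1O[C@@H]2C[C@H]1O[C@@H]2[C@@H](Br)[C@@H]1O[C@H]1C/C=C/CC)(C(C)C)C(C)C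
F3 | step 8 | (2S,3R,5R)‑5‑{[(2S,3S)‑3‑((E)‑pent‑2‑en‑1‑yl)oxiran‑2‑yl]ethynyl}‑2‑(triisopropylsilylethynyl)oxolan‑3‑ol | CC(C)[Si](C#C[C@@H]1O[C@@H](C#C[C@@H]2O[C@H]2C/C=C/CC)C[C@H]1O)(C(C)C)C(C)C
F4 | step 7 | (4E)‑hept‑4‑enoic acid | CC/C=C/CCC(=O)O
F5 | step 7 | (4R)‑4‑benzyl‑3‑[(4E)‑hept‑4‑enoyl]‑1,3‑oxazolidin‑2‑one | CC/C=C/CCC(=O)N1[C@H](Cc2ccccc2)COC1=O
F6 | step 7 | (4R)‑4‑benzyl‑3‑[(2R,4E)‑2‑bromohept‑4‑enoyl]‑1,3‑oxazolidin‑2‑one | CC/C=C/C[C@@H](Br)C(=O)N1[C@H](Cc2ccccc2)COC1=O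
F7 | step 7 | (2R,4E)‑2‑bromohept‑4‑en‑1‑ol | CC/C=C/C[C@@H](Br)CO
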